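**Retrosynthetic overview**

1. Target ⇐ Horner–Wadsworth–Emmons olefination of a C13 methyl ketone and deprotection ⇐ trans-decalin ester ⇐ Li/NH3 reductive methylation (sets C5–H and the C4 quaternary centre) ⇐ bicyclic enoate with C4=C5 and C8=C17.
2. Key disconnection: C5–C6 and C7–C8. Ring B is closed last by stitching an ethane-1,2-diyl unit (1,2-bis(pinacolboryl)ethane) between two alkenyl triflates on a ring A precursor.
3. Enabling feature: in ring B, C5 and C8 are 1,4-related through C10–C9 and both can be alkenyl carbons. C5 is the β-carbon of the C19–C4=C5 enoate (from a β-keto ester) and C8 is the carbon of the exocyclic C8=C17 methylene (from a methyl ketone), so the saturated C6–C7 pair is the only link missing.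
4. Ring A ⇐ Dieckmann closure (C4–C5) of a bis-lactone built from two chiral-pool lactones. The methyl carbinol carbon of (S)-angelica lactone (future C8) relays to C9 (anti conjugate addition) and C10 (anti alkylation) and is later oxidised away.
5. Order of ring formation: lactone template → ring A (Dieckmann) → ring B (key step).

Key step: step 9

Remark: labdane numbering of the target is used for every intermediate (C19 = carboxyl carbon on C4, C17 = methylene carbon on C8, C20 = methyl on C10); lactone 1 and diboron reagent 14 are taken as purchasable.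

**Route**

Step 1
Reactants: 1 (S)-5-methylfuran-2(5H)-one; 2 2-(2-bromoethyl)-2-methyl-1,3-dioxolane
Product: 4 (4R,5S)-5-methyl-4-[2-(2-methyl-1,3-dioxolan-2-yl)ethyl]dihydrofuran-2(3H)-one, via Grignard reagent 3 (not isolated)
Conditions: 2, Mg, THF, 25 °C; then 1, CuBr·SMe2 (10 mol %), THF, −78 to −40 °C; H2O
Reagents that add atoms: none
Why: Copper-catalysed conjugate addition of a Grignard reagent to a butenolide should take place anti to the methyl group on the carbinol carbon (future C8) and so set C9 by 1,2-induction from the bought stereocenter.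

Step 2
Reactants: 4 (4R,5S)-5-methyl-4-[2-(2-methyl-1,3-dioxolan-2-yl)ethyl]dihydrofuran-2(3H)-one
Product: 5 (3R,4R,5S)-3,5-dimethyl-4-[2-(2-methyl-1,3-dioxolan-2-yl)ethyl]dihydrofuran-2(3H)-one
Conditions: LiN(iPr)2, THF, −78 °C; MeI, −78 to −20 °C
Reagents that add atoms: iodomethane, CI
Why: Enolate alkylation (lactone α-methylation) should put the future C20 methyl trans to the C9 chain, and the configuration created here at C10 is only provisional because the centre is re-enolised in step 4.

Step 3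
Reactants: 6 (S)-5-(hydroxymethyl)dihydrofuran-2(3H)-one
Product: 7 [(2S)-5-oxotetrahydrofuran-2-yl]methyl trifluoromethanesulfonate
Conditions: Tf2O, pyridine, CH2Cl2, −40 °C
Reagents that add atoms: trifluoromethanesulfonic anhydride, O=S(=O)(OS(=O)(=O)C(F)(F)F)C(F)(F)F
Why: O-Sulfonylation of a primary alcohol does not touch the C2 stereocenter and gives an alkyl triflate reactive enough for a quaternising enolate alkylation at −78 °C.

Step 4
Reactants: 5 (3R,4R,5S)-3,5-dimethyl-4-[2-(2-methyl-1,3-dioxolan-2-yl)ethyl]dihydrofuran-2(3H)-one; 7 [(2S)-5-oxotetrahydrofuran-2-yl]methyl trifluoromethanesulfonate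
Product: 9 (3R,4R,5S)-3,5-dimethyl-4-[2-(2-methyl-1,3-dioxolan-2-yl)ethyl]-3-{[(2S)-5-oxotetrahydrofuran-2-yl]methyl}dihydrofuran-2(3H)-one, via lithium lactone enolate 8 (not isolated)
Conditions: LiN(iPr)2, THF, −78 °C; then 7, −78 to −40 °C
Reagents that add atoms: none
Why: SN2 alkylation of the tetrasubstituted lithium enolate 8 with the primary triflate should occur on the face anti to the adjacent C9 chain, which sets the quaternary C10 (C1 trans and methyl cis to the C9 chain) by 1,2-induction.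

Step 5
Reactants: 9 (3R,4R,5S)-3,5-dimethyl-4-[2-(2-methyl-1,3-dioxolan-2-yl)ethyl]-3-{[(2S)-5-oxotetrahydrofuran-2-yl]methyl}dihydrofuran-2(3H)-one
Product: 10 2-(trimethylsilyl)ethyl (3R,5R)-2,5-dihydroxy-3-[(2S,3R)-2-hydroxy-5-(2-methyl-1,3-dioxolan-2-yl)pentan-3-yl]-3-methylcyclohex-1-ene-1-carboxylate (ring A β-keto ester drawn as its enol)
Conditions: NaH, Me3SiCH2CH2OH, THF, 60 °C; then AcOH
Reagents that add atoms: 2-(trimethylsilyl)ethanol, C[Si](C)(C)CCO
Why: Alkoxide opening of the γ-lactone to the C19 ester, then Dieckmann condensation of its C4 enolate on the lactone carbonyl C5 (six-membered ring A, only C4 can enolise, driven by the β-keto ester enolate), should release the C2 and C8 carbinols without touching a stereocenter.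

Step 6
Reactants: 10 2-(trimethylsilyl)ethyl (3R,5R)-2,5-dihydroxy-3-[(2S,3R)-2-hydroxy-5-(2-methyl-1,3-dioxolan-2-yl)pentan-3-yl]-3-methylcyclohex-1-ene-1-carboxylate
Product: 11 2-(trimethylsilyl)ethyl (3R,5R)-5-[(tert-butyldimethylsilyl)oxy]-2-hydroxy-3-[(2S,3R)-2-hydroxy-5-(2-methyl-1,3-dioxolan-2-yl)pentan-3-yl]-3-methylcyclohex-1-ene-1-carboxylate
Conditions: t-BuMe2SiCl (1.1 equiv), imidazole, DMF, 0 °C
Reagents that add atoms: tert-butyldimethylsilyl chloride, CC(C)(C)[Si](C)(C)Cl
Why: Silyl ether formation should be selective for the unhindered ring carbinol at C2 because the C8 carbinol is flanked by the branched C9 and partly masked as the five-membered hemiketal with the C5 carbonyl.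

Step 7
Reactants: 11 2-(trimethylsilyl)ethyl (3R,5R)-5-[(tert-butyldimethylsilyl)oxy]-2-hydroxy-3-[(2S,3R)-2-hydroxy-5-(2-methyl-1,3-dioxolan-2-yl)pentan-3-yl]-3-methylcyclohex-1-ene-1-carboxylate
Product: 12 2-(trimethylsilyl)ethyl (3R,5R)-5-[(tert-butyldimethylsilyl)oxy]-2-hydroxy-3-methyl-3-[(3R)-5-(2-methyl-1,3-dioxolan-2-yl)-2-oxopentan-3-yl]cyclohex-1-ene-1-carboxylate
Conditions: Pr4N[RuO4] (5 mol %), N-methylmorpholine N-oxide, 4 Å MS, CH2Cl2, 23 °C
Reagents that add atoms: none
Why: Perruthenate-catalysed (Ley–Griffith) oxidation of the secondary C8 carbinol gives the methyl ketone and removes the stereocenter that has done its relay work.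

Step 8
Reactants: 12 2-(trimethylsilyl)ethyl (3R,5R)-5-[(tert-butyldimethylsilyl)oxy]-2-hydroxy-3-methyl-3-[(3R)-5-(2-methyl-1,3-dioxolan-2-yl)-2-oxopentan-3-yl]cyclohex-1-ene-1-carboxylate
Product: 13 2-(trimethylsilyl)ethyl (3R,5R)-5-[(tert-butyldimethylsilyl)oxy]-3-methyl-3-[(3R)-5-(2-methyl-1,3-dioxolan-2-yl)-2-(trifluoromethylsulfonyloxy)pent-1-en-3-yl]-2-(trifluoromethylsulfonyloxy)cyclohex-1-ene-1-carboxylate
Conditions: KN(SiMe3)2 (2.3 equiv), THF, −78 °C; PhNTf2 (2.5 equiv), −78 to 23 °C
Reagents that add atoms: N-phenylbis(trifluoromethanesulfonimide), O=S(=O)(N(c1ccccc1)S(=O)(=O)C(F)(F)F)C(F)(F)F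
Why: Double enolate O-triflation: the first equivalent of base forms the β-keto ester enolate and the second deprotonates the methyl ketone kinetically at C17, so both oxygen atoms are sulfonylated and C9 is not epimerised.

Step 9
Reactants: 13 bis(alkenyl triflate) (name as in step 8); 14 1,2-bis(4,4,5,5-tetramethyl-1,3,2-dioxaborolan-2-yl)ethane
Product: 16 2-(trimethylsilyl)ethyl 2α-[(tert-butyldimethylsilyl)oxy]-13,13-(ethylenedioxy)-14,15,18-trinorlabda-4,8(17)-dien-19-oate, via homoallylic pinacol boronate 15 (not isolated)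
Conditions: 14 (1.05 equiv, slow addition), Pd(OAc)2 (10 mol %), RuPhos (20 mol %), K3PO4, THF/H2O 10:1, 70 °C, 0.01 M
Reagents that add atoms: none
Why: Proposed new method: a formal (4+2) "ethylene stitching" in which zerovalent palladium inserts into one alkenyl triflate, a hydroxide-activated primary C–B bond of 14 transmetalates (helped by the neighbouring boron, as in mono-couplings of vicinal bis(boronates)) and reductive elimination gives 15, whose remaining alkyl–boron bond then couples intramolecularly with the second alkenyl triflate. The closest known reaction types are the B-alkyl Suzuki–Miyaura coupling of alkenyl triflates, the site-selective cross-coupling of 1,2-bis(boronates) and intramolecular B-alkyl Suzuki ring closures that leave an exocyclic methylene; using one ethane-1,2-diyl diboron reagent for both bonds is the untested part. Ring B is closed in the second coupling by C(sp3)–C(sp2) reductive elimination from a seven-membered palladacycle, with C8=C17 left exocyclic and C4=C5 left conjugated to C19. No stereocenter is created: C9 and C10 are carried through unchanged, and C5 stays sp2 so that the ring fusion can be set by protonation in step 10. The step needs no site selectivity, because either triflate may react first and both orders converge on 16, but reductive elimination must outrun β-hydride elimination and cyclisation must outrun oligomerisation and triflate hydrolysis. In the substrate this is helped by both electrophilic carbons being alkenyl and by the quaternary C10 and branched C9 holding C5 and C8 close together; the bulky biarylphosphine, the mild base and slow addition at high dilution support it.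

Step 10
Reactants: 16 2-(trimethylsilyl)ethyl 2α-[(tert-butyldimethylsilyl)oxy]-13,13-(ethylenedioxy)-14,15,18-trinorlabda-4,8(17)-dien-19-oate
Product: 18 2-(trimethylsilyl)ethyl 2α-[(tert-butyldimethylsilyl)oxy]-13,13-(ethylenedioxy)-14,15-dinorlabd-8(17)-en-19-oate, via lithium ester enolate 17 (not isolated)
Conditions: Li, NH3(l), THF, t-BuOH (1 equiv), −78 °C; then MeI, −78 to −33 °C
Reagents that add atoms: iodomethane, CI
Why: Dissolving-metal (Birch-type) reductive alkylation of the enoate should protonate C5 axially from the α-face to give the trans-decalin and then methylate the exocyclic ester enolate 17 from the α-face anti to the axial C10 methyl, which sets C4 with an equatorial methyl and an axial ester.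

Step 11
Reactants: 18 2-(trimethylsilyl)ethyl 2α-[(tert-butyldimethylsilyl)oxy]-13,13-(ethylenedioxy)-14,15-dinorlabd-8(17)-en-19-oate
Product: 19 2-(trimethylsilyl)ethyl 2α-[(tert-butyldimethylsilyl)oxy]-13-oxo-14,15-dinorlabd-8(17)-en-19-oate
Conditions: pyridinium p-toluenesulfonate (cat.), acetone/H2O, 50 °C
Reagents that add atoms: water, O
Why: Acid-catalysed hydrolysis of the dioxolane under conditions mild enough for the secondary silyl ether, the silylethyl ester and the exocyclic alkene.

Step 12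
Reactants: 19 2-(trimethylsilyl)ethyl 2α-[(tert-butyldimethylsilyl)oxy]-13-oxo-14,15-dinorlabd-8(17)-en-19-oate; 20 triethyl phosphonoacetate
Product: 21 15-ethyl 19-[2-(trimethylsilyl)ethyl] (13E)-2α-[(tert-butyldimethylsilyl)oxy]labda-8(17),13-diene-15,19-dioate
Conditions: NaH, THF, 0 to 60 °C
Reagents that add atoms: none
Why: Horner–Wadsworth–Emmons olefination of the methyl ketone should give mainly the E-configured trisubstituted enoate because the ester prefers to lie anti to the larger C12 chain in the oxaphosphetane.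

Step 13
Reactants: 21 15-ethyl 19-[2-(trimethylsilyl)ethyl] (13E)-2α-[(tert-butyldimethylsilyl)oxy]labda-8(17),13-diene-15,19-dioate
Product: 22 (13E)-15-ethoxy-2α-hydroxy-15-oxolabda-8(17),13-dien-19-oic acid
Conditions: Bu4NF, THF, 45 °C; aq. HCl work-up
Reagents that add atoms: none
Why: Fluoride-induced β-elimination of the 2-(trimethylsilyl)ethyl ester (attack at silicon, so the hindered axial C19 carbonyl is no obstacle) and desilylation of the C2 ether occur in the same operation.

Step 14
Reactants: 22 (13E)-15-ethoxy-2α-hydroxy-15-oxolabda-8(17),13-dien-19-oic acid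
Product: 23 hypoxyterpoid A [(13E)-2α-hydroxylabda-8(17),13-diene-15,19-dioic acid]
Conditions: LiOH, THF/MeOH/H2O, 40 °C; then 1 M HCl
Reagents that add atoms: lithium hydroxide, [Li+].[OH-]
Why: Saponification of the unhindered conjugated ethyl ester gives the diacid without touching any stereocenter or the trisubstituted E-alkene.

**Compound list**

1 | (S)-5-methylfuran-2(5H)-one | C[C@H]1C=CC(=O)O1 | starting material
2 | 2-(2-bromoethyl)-2-methyl-1,3-dioxolane | CC1(CCBr)OCCO1 | starting material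
3 | [2-(2-methyl-1,3-dioxolan-2-yl)ethyl]magnesium bromide | CC1(CC[Mg]Br)OCCO1 | intermediate
4 | (4R,5S)-5-methyl-4-[2-(2-methyl-1,3-dioxolan-2-yl)ethyl]dihydrofuran-2(3H)-one | C[C@@H]1OC(=O)C[C@H]1CCC1(C)OCCO1 | intermediate
5 | (3R,4R,5S)-3,5-dimethyl-4-[2-(2-methyl-1,3-dioxolan-2-yl)ethyl]dihydrofuran-2(3H)-one | C[C@@H]1OC(=O)[C@H](C)[C@H]1CCC1(C)OCCO1 | intermediate
6 | (S)-5-(hydroxymethyl)dihydrofuran-2(3H)-one | OC[C@@H]1CCC(=O)O1 | starting material
7 | [(2S)-5-oxotetrahydrofuran-2-yl]methyl trifluoromethanesulfonate | FC(F)(F)S(=O)(=O)OC[C@@H]1CCC(=O)O1 | intermediate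
8 | lithium enolate of lactone 5 | C[C@@H]1OC(O[Li])=C(C)[C@H]1CCC1(C)OCCO1 | intermediate
9 | (3R,4R,5S)-3,5-dimethyl-4-[2-(2-methyl-1,3-dioxolan-2-yl)ethyl]-3-{[(2S)-5-oxotetrahydrofuran-2-yl]methyl}dihydrofuran-2(3H)-one | C[C@@H]1OC(=O)[C@](C)(C[C@@H]2CCC(=O)O2)[C@H]1CCC1(C)OCCO1 | intermediate
10 | 2-(trimethylsilyl)ethyl (3R,5R)-2,5-dihydroxy-3-[(2S,3R)-2-hydroxy-5-(2-methyl-1,3-dioxolan-2-yl)pentan-3-yl]-3-methylcyclohex-1-ene-1-carboxylate (enol form) | C[C@H](O)[C@H](CCC1(C)OCCO1)[C@@]2(C)C[C@@H](O)CC(C(=O)OCC[Si](C)(C)C)=C2O | intermediate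
11 | 2-(trimethylsilyl)ethyl (3R,5R)-5-[(tert-butyldimethylsilyl)oxy]-2-hydroxy-3-[(2S,3R)-2-hydroxy-5-(2-methyl-1,3-dioxolan-2-yl)pentan-3-yl]-3-methylcyclohex-1-ene-1-carboxylate | C[C@H](O)[C@H](CCC1(C)OCCO1)[C@@]2(C)C[C@@H](O[Si](C)(C)C(C)(C)C)CC(C(=O)OCC[Si](C)(C)C)=C2O | intermediate
12 | 2-(trimethylsilyl)ethyl (3R,5R)-5-[(tert-butyldimethylsilyl)oxy]-2-hydroxy-3-methyl-3-[(3R)-5-(2-methyl-1,3-dioxolan-2-yl)-2-oxopentan-3-yl]cyclohex-1-ene-1-carboxylate | CC(=O)[C@H](CCC1(C)OCCO1)[C@@]2(C)C[C@@H](O[Si](C)(C)C(C)(C)C)CC(C(=O)OCC[Si](C)(C)C)=C2O | intermediate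
13 | 2-(trimethylsilyl)ethyl (3R,5R)-5-[(tert-butyldimethylsilyl)oxy]-3-methyl-3-[(3R)-5-(2-methyl-1,3-dioxolan-2-yl)-2-(trifluoromethylsulfonyloxy)pent-1-en-3-yl]-2-(trifluoromethylsulfonyloxy)cyclohex-1-ene-1-carboxylate | C=C(OS(=O)(=O)C(F)(F)F)[C@H](CCC1(C)OCCO1)[C@@]2(C)C[C@@H](O[Si](C)(C)C(C)(C)C)CC(C(=O)OCC[Si](C)(C)C)=C2OS(=O)(=O)C(F)(F)F | intermediate
14 | 1,2-bis(4,4,5,5-tetramethyl-1,3,2-dioxaborolan-2-yl)ethane | CC1(C)OB(CCB2OC(C)(C)C(C)(C)O2)OC1(C)C | starting material
15 | mono-coupled homoallylic pinacol boronate (C8 triflate of 13 replaced by CH2CH2Bpin) | C=C(CCB1OC(C)(C)C(C)(C)O1)[C@H](CCC1(C)OCCO1)[C@@]2(C)C[C@@H](O[Si](C)(C)C(C)(C)C)CC(C(=O)OCC[Si](C)(C)C)=C2OS(=O)(=O)C(F)(F)F | intermediate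
16 | 2-(trimethylsilyl)ethyl 2α-[(tert-butyldimethylsilyl)oxy]-13,13-(ethylenedioxy)-14,15,18-trinorlabda-4,8(17)-dien-19-oate | C=C1CCC2=C(C(=O)OCC[Si](C)(C)C)C[C@H](O[Si](C)(C)C(C)(C)C)C[C@]2(C)[C@H]1CCC1(C)OCCO1 | intermediate
17 | lithium ester enolate from reduction of 16 (5α-H, C4=C19 enolate) | C=C1CC[C@@H]2[C@](C)(C[C@@H](O[Si](C)(C)C(C)(C)C)CC2=C(O[Li])OCC[Si](C)(C)C)[C@H]1CCC1(C)OCCO1 | intermediate
18 | 2-(trimethylsilyl)ethyl 2α-[(tert-butyldimethylsilyl)oxy]-13,13-(ethylenedioxy)-14,15-dinorlabd-8(17)-en-19-oate | C=C1CC[C@@H]2[C@](C)(C[C@@H](O[Si](C)(C)C(C)(C)C)C[C@]2(C)C(=O)OCC[Si](C)(C)C)[C@H]1CCC1(C)OCCO1 | intermediate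
19 | 2-(trimethylsilyl)ethyl 2α-[(tert-butyldimethylsilyl)oxy]-13-oxo-14,15-dinorlabd-8(17)-en-19-oate | C=C1CC[C@@H]2[C@](C)(C[C@@H](O[Si](C)(C)C(C)(C)C)C[C@]2(C)C(=O)OCC[Si](C)(C)C)[C@H]1CCC(C)=O | intermediate
20 | triethyl phosphonoacetate | CCOC(=O)CP(=O)(OCC)OCC | starting material
21 | 15-ethyl 19-[2-(trimethylsilyl)ethyl] (13E)-2α-[(tert-butyldimethylsilyl)oxy]labda-8(17),13-diene-15,19-dioate | C=C1CC[C@@H]2[C@](C)(C[C@@H](O[Si](C)(C)C(C)(C)C)C[C@]2(C)C(=O)OCC[Si](C)(C)C)[C@H]1CC/C(C)=C/C(=O)OCC | intermediate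
22 | (13E)-15-ethoxy-2α-hydroxy-15-oxolabda-8(17),13-dien-19-oic acid | C=C1CC[C@@H]2[C@](C)(C[C@@H](O)C[C@]2(C)C(=O)O)[C@H]1CC/C(C)=C/C(=O)OCC | intermediate
23 | hypoxyterpoid A | C=C1CC[C@@H]2[C@](C)(C[C@@H](O)C[C@]2(C)C(=O)O)[C@H]1CC/C(C)=C/C(=O)O | target

**Step count and risks**

Total: 14 steps. Longest linear sequence: 13 steps (from 1 through steps 1, 2 and 4–14; step 3 is a one-step branch).

Steps most likely to fail:

Step 9 (proposed new method). The second, intramolecular transmetalation of the unactivated primary alkylboronate may be too slow, so that β-hydride elimination, protodeboronation, hydrolysis of the enol triflate or intermolecular oligomerisation take over. The fallback uses known chemistry, sets out from 12 and returns at 16. Treatment of 12 with KN(SiMe3)2 (2.2 equiv) and only one equivalent of PhNTf2 at −78 °C should sulfonylate the more reactive methyl ketone enolate and give the mono(enol triflate) F1. Stille coupling with tributyl(vinyl)stannane (Pd(PPh3)4, LiCl, THF) gives the 2-substituted buta-1,3-diene F2. NaH and PhNTf2 convert its β-keto ester into the diene enol triflate F3. 9-BBN then hydroborates the monosubstituted vinyl terminus (the C8=C17 unit is shielded by C9) to the B-alkyl-9-BBN adduct F4, which is cyclised without isolation by intramolecular B-alkyl Suzuki–Miyaura coupling (Pd(dppf)Cl2, K3PO4, DMF/H2O) to 16.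

Step 4. Proton transfer from the α-methylene of the electrophile's own lactone to the hindered enolate, O-alkylation, or elimination of triflic acid may outrun the quaternising C-alkylation. The fallback sets out from 5 and returns at 9. (R)-Glycidol is converted with Tf2O into (S)-glycidyl triflate F5, an electrophile without acidic C–H. Enolate 8 is alkylated with it by direct displacement, with the same anti facial control, to give the epoxide F6. Sodium dimethyl malonate opens the epoxide at its terminal carbon and the resulting alkoxide lactonises to the α-methoxycarbonyl lactone F7. Krapcho demethoxycarbonylation (LiCl, wet DMSO, 140 °C) then gives 9.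

Step 12. Olefination of a methyl ketone may proceed with poor E/Z selectivity and give an inseparable mixture of geometric isomers. The fallback sets out from 19 and returns at 21. Kinetic enolisation towards the methyl group (LiN(iPr)2, −78 °C) and trapping with PhNTf2 gives the terminal enol triflate F8. Excess LiN(iPr)2 eliminates it to the terminal alkyne F9. Negishi carboalumination (AlMe3, Cp2ZrCl2 cat., CH2Cl2) followed by ethyl chloroformate adds methyl and the ester syn across the alkyne and gives 21 as the E isomer only.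

Further compounds
F1 | step 9 | 2-(trimethylsilyl)ethyl (3R,5R)-5-[(tert-butyldimethylsilyl)oxy]-2-hydroxy-3-methyl-3-[(3R)-5-(2-methyl-1,3-dioxolan-2-yl)-2-(trifluoromethylsulfonyloxy)pent-1-en-3-yl]cyclohex-1-ene-1-carboxylate | C=C(OS(=O)(=O)C(F)(F)F)[C@H](CCC1(C)OCCO1)[C@@]2(C)C[C@@H](O[Si](C)(C)C(C)(C)C)CC(C(=O)OCC[Si](C)(C)C)=C2O
F2 | step 9 | 2-substituted buta-1,3-diene (vinyl in place of the triflate of F1) | C=CC(=C)[C@H](CCC1(C)OCCO1)[C@@]2(C)C[C@@H](O[Si](C)(C)C(C)(C)C)CC(C(=O)OCC[Si](C)(C)C)=C2O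
F3 | step 9 | diene enol triflate (C5 triflate of F2) | C=CC(=C)[C@H](CCC1(C)OCCO1)[C@@]2(C)C[C@@H](O[Si](C)(C)C(C)(C)C)CC(C(=O)OCC[Si](C)(C)C)=C2OS(=O)(=O)C(F)(F)F
F4 | step 9 | B-alkyl-9-BBN adduct of F3 (boron on C6) | C=C(CCB1C2CCCC1CCC2)[C@H](CCC1(C)OCCO1)[C@@]2(C)C[C@@H](O[Si](C)(C)C(C)(C)C)CC(C(=O)OCC[Si](C)(C)C)=C2OS(=O)(=O)C(F)(F)F
F5 | step 4 | (S)-glycidyl trifluoromethanesulfonate | FC(F)(F)S(=O)(=O)OC[C@@H]1CO1
F6 | step 4 | (3R,4R,5S)-3,5-dimethyl-4-[2-(2-methyl-1,3-dioxolan-2-yl)ethyl]-3-[(2R)-oxiran-2-ylmethyl]dihydrofuran-2(3H)-one | C[C@@H]1OC(=O)[C@](C)(C[C@@H]2CO2)[C@H]1CCC1(C)OCCO1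
F7 | step 4 | α-methoxycarbonyl derivative of bis-lactone 9 (mixture at the malonate carbon) | C[C@@H]1OC(=O)[C@](C)(C[C@@H]2CC(C(=O)OC)C(=O)O2)[C@H]1CCC1(C)OCCO1
F8 | step 12 | terminal enol triflate of ketone 19 | C=C1CC[C@@H]2[C@](C)(C[C@@H](O[Si](C)(C)C(C)(C)C)C[C@]2(C)C(=O)OCC[Si](C)(C)C)[C@H]1CCC(=C)OS(=O)(=O)C(F)(F)F
F9 | step 12 | terminal alkyne (C13≡C14) | C=C1CC[C@@H]2[C@](C)(C[C@@H](O[Si](C)(C)C(C)(C)C)C[C@]2(C)C(=O)OCC[Si](C)(C)C)[C@H]1CCC#C
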